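**Strategy.** Ring C is closed through its C2–C3 bond, made as a C2=C3 enol ether. The step exploits that C2 carries both the ring oxygen O1 and ring B, so it is the carbonyl carbon of an aryl benzoate in disguise, while C3–C4 map onto an ortho-allyl group on ring A. A titanium alkylidene olefinic-ester cyclization (ring-closing ester–olefin metathesis) converts the open-chain ester, which has neither ring C nor a stereocenter, into the flav-2-ene in one operation. Asymmetric hydroboration then sets C2 and C3, an oxidation–reduction pair turns C3 to the 2,3-cis series, and galloylation and hydrogenolysis complete the synthesis.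

Key step: step 6

Assumption: IpcBH2 made from (+)-α-pinene is taken to select the face of the C2=C3 bond of 11 in the same sense as it does for 1-arylcycloalkenes, which leads to the (2R,3S) alcohol; should the sense prove opposite, the reagent from (−)-α-pinene is used instead.

Step 1
Reactants: 1 3,5-bis(benzyloxy)phenol; 2 allyl bromide
Product: 3 1-(allyloxy)-3,5-bis(benzyloxy)benzene
Conditions: K2CO3, acetone, reflux
Reagents that add atoms: none
Why: Williamson ether synthesis; the phenoxide is O-alkylated by the allylic bromide in an SN2 reaction.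

Step 2
Reactants: 3 1-(allyloxy)-3,5-bis(benzyloxy)benzene
Product: 4 2-allyl-3,5-bis(benzyloxy)phenol
Conditions: PhNEt2, 190 °C, argon
Reagents that add atoms: none
Why: Aromatic Claisen rearrangement ([3,3] shift, then tautomerization); the two ortho positions are equivalent, so the allyl group should arrive only between OH and OBn, as C4a of ring A requires.

Step 3
Reactants: 5 methyl 3,4,5-tris(benzyloxy)benzoate
Product: 6 methyl 3,5-bis(benzyloxy)-4-hydroxybenzoate
Conditions: MgBr2·OEt2 (1.2 equiv), toluene/Et2O, 75 °C; then 1 M HCl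
Reagents that add atoms: none
Why: Lewis-acid-mediated regioselective benzyl ether cleavage: the 4-benzyloxy group, twisted out of the ring plane by its two ortho neighbours, is the most Lewis-basic oxygen and is chelated by magnesium together with a flanking oxygen, so bromide should remove this benzyl group by SN2 and leave the phenoxide para to the ester, the best leaving group of the three.

Step 4
Reactants: 6 methyl 3,5-bis(benzyloxy)-4-hydroxybenzoate; 7 iodomethane
Product: 9 3,5-bis(benzyloxy)-4-methoxybenzoic acid, via methyl ester 8 (not isolated)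
Conditions: MeI, K2CO3, DMF, rt; then NaOH, MeOH/H2O, 65 °C; then HCl
Reagents that add atoms: sodium hydroxide, [Na+].[OH-] (one oxygen of the carboxyl group)
Why: Williamson O-methylation of the phenoxide followed by saponification of the methyl ester in the same flask; the benzyl ethers are stable to both operations.

Step 5
Reactants: 4 2-allyl-3,5-bis(benzyloxy)phenol; 9 3,5-bis(benzyloxy)-4-methoxybenzoic acid
Product: 10 2-allyl-3,5-bis(benzyloxy)phenyl 3,5-bis(benzyloxy)-4-methoxybenzoate
Conditions: DCC, DMAP (cat.), CH2Cl2, 0 °C to rt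
Reagents that add atoms: none
Why: Steglich esterification; the O-acylisourea is passed on by DMAP to the phenol, which installs O1–C2 with C2 at the ester oxidation level.

Step 6
Reactants: 10 2-allyl-3,5-bis(benzyloxy)phenyl 3,5-bis(benzyloxy)-4-methoxybenzoate
Product: 11 5,7-bis(benzyloxy)-2-[3,5-bis(benzyloxy)-4-methoxyphenyl]-4H-chromene
Conditions: TiCl4, TMEDA, Zn, PbCl2 (cat.), CH3CHBr2, THF/CH2Cl2, 0 to 65 °C; K2CO3 work-up, Et3N-deactivated silica
Reagents that add atoms: none
Why: Olefinic-ester cyclization with the Takai–Utimoto reagent: the reduced titanium ethylidene first exchanges with the terminal CH=CH2 of the allyl group by [2+2]/retro-[2+2] (propene leaves), placing a titanium alkylidene on C3, which then adds across the C2=O of the aryl benzoate and cycloreverts through an oxatitanacyclobutane to the C2=C3 enol ether and a titanium oxo species. The closest known reaction types are the direct conversion of olefinic esters into cyclic enol ethers with reduced titanium alkylidenes and the titanium-mediated methylenation of phenyl benzoates to aryl vinyl ethers. Ring C closes as a six-membered ring by intramolecular carbonyl olefination (ring-closing ester–olefin metathesis), the ortho placement of ester oxygen and allyl group on ring A holding the partners together. No stereocenter is formed; the planar flav-2-ene is the substrate on which C2 and C3 are set in step 7. The selectivity needed is ring closure over simple ethylidenation of the ester and over allyl-to-propenyl isomerization; the ethylidene reagent, which prefers the unhindered monosubstituted olefin, and the six-membered ring size should secure it, and the benzyl ethers and the methoxy group are inert to the reagent.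

Step 7
Reactants: 11 5,7-bis(benzyloxy)-2-[3,5-bis(benzyloxy)-4-methoxyphenyl]-4H-chromene
Product: 13 (2R,3S)-5,7-bis(benzyloxy)-2-[3,5-bis(benzyloxy)-4-methoxyphenyl]chroman-3-ol, via C3 isopinocampheylborane 12 (not isolated)
Conditions: IpcBH2 [from (+)-α-pinene], THF, −25 to 0 °C; then NaOH, H2O2, H2O, 0 °C to rt
Reagents that add atoms: hydrogen peroxide, OO (oxygen at C3 of 13); IpcBH2, C[C@H]1[C@H](B)C[C@@H]2C[C@H]1C2(C)C (boron and isopinocampheyl group of 12 only, hydrogen at C2 of 13)
Why: Asymmetric hydroboration–oxidation: H–B adds syn with boron at C3 (β to O1, remote from the aryl-bearing C2), which gives the 2,3-trans relationship, the chiral borane selects the face (reagent control) to give (2R,3S), and the C–B bond is oxidized with retention.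

Step 8
Reactants: 13 (2R,3S)-5,7-bis(benzyloxy)-2-[3,5-bis(benzyloxy)-4-methoxyphenyl]chroman-3-ol
Product: 14 (2R)-5,7-bis(benzyloxy)-2-[3,5-bis(benzyloxy)-4-methoxyphenyl]chroman-3-one
Conditions: Dess–Martin periodinane, CH2Cl2, 0 °C to rt
Reagents that add atoms: none
Why: Dess–Martin oxidation is neutral and non-enolizing, so the 3-ketone should form without loss of the C2 configuration.

Step 9
Reactants: 14 (2R)-5,7-bis(benzyloxy)-2-[3,5-bis(benzyloxy)-4-methoxyphenyl]chroman-3-one
Product: 15 (2R,3R)-5,7-bis(benzyloxy)-2-[3,5-bis(benzyloxy)-4-methoxyphenyl]chroman-3-ol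
Conditions: LiBH(s-Bu)3 (L-Selectride), THF, −78 °C; then H2O
Reagents that add atoms: none
Why: Substrate-controlled reduction with a bulky hydride: attack on the C3 carbonyl from the face opposite the C2 aryl group should place the new 3-OH cis to ring B, giving (2R,3R).

Step 10
Reactants: 15 (2R,3R)-5,7-bis(benzyloxy)-2-[3,5-bis(benzyloxy)-4-methoxyphenyl]chroman-3-ol; 16 3,4,5-tris(benzyloxy)benzoic acid
Product: 17 (2R,3R)-5,7-bis(benzyloxy)-2-[3,5-bis(benzyloxy)-4-methoxyphenyl]chroman-3-yl 3,4,5-tris(benzyloxy)benzoate
Conditions: DCC, DMAP, CH2Cl2, rt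
Reagents that add atoms: none
Why: Steglich esterification acylates the 3-OH at oxygen, so the C3 configuration is retained.

Step 11
Reactants: 17 (2R,3R)-5,7-bis(benzyloxy)-2-[3,5-bis(benzyloxy)-4-methoxyphenyl]chroman-3-yl 3,4,5-tris(benzyloxy)benzoate
Product: 18 4'-O-methylepigallocatechin-3-O-gallate
Conditions: H2 (1 atm), Pd(OH)2/C, THF/MeOH, rt
Reagents that add atoms: none
Why: Hydrogenolysis of the seven benzyl ethers should leave the gallate ester, the methyl ether and both stereocenters untouched.

**Compound list**

1 | 3,5-bis(benzyloxy)phenol | Oc1cc(OCc2ccccc2)cc(OCc2ccccc2)c1 | starting material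
2 | allyl bromide | C=CCBr | starting material
3 | 1-(allyloxy)-3,5-bis(benzyloxy)benzene | C=CCOc1cc(OCc2ccccc2)cc(OCc2ccccc2)c1 | intermediate
4 | 2-allyl-3,5-bis(benzyloxy)phenol | C=CCc1c(O)cc(OCc2ccccc2)cc1OCc1ccccc1 | intermediate
5 | methyl 3,4,5-tris(benzyloxy)benzoate | COC(=O)c1cc(OCc2ccccc2)c(OCc2ccccc2)c(OCc2ccccc2)c1 | starting material
6 | methyl 3,5-bis(benzyloxy)-4-hydroxybenzoate | COC(=O)c1cc(OCc2ccccc2)c(O)c(OCc2ccccc2)c1 | intermediate
7 | iodomethane | CI | starting material
8 | methyl 3,5-bis(benzyloxy)-4-methoxybenzoate | COC(=O)c1cc(OCc2ccccc2)c(OC)c(OCc2ccccc2)c1 | intermediate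
9 | 3,5-bis(benzyloxy)-4-methoxybenzoic acid | COc1c(OCc2ccccc2)cc(C(=O)O)cc1OCc1ccccc1 | intermediate
10 | 2-allyl-3,5-bis(benzyloxy)phenyl 3,5-bis(benzyloxy)-4-methoxybenzoate | COc1c(OCc2ccccc2)cc(C(=O)Oc2cc(OCc3ccccc3)cc(OCc3ccccc3)c2CC=C)cc1OCc1ccccc1 | intermediate
11 | 5,7-bis(benzyloxy)-2-[3,5-bis(benzyloxy)-4-methoxyphenyl]-4H-chromene | COc1c(OCc2ccccc2)cc(C2=CCc3c(OCc4ccccc4)cc(OCc4ccccc4)cc3O2)cc1OCc1ccccc1 | intermediate
12 | [(2S,3S)-5,7-bis(benzyloxy)-2-[3,5-bis(benzyloxy)-4-methoxyphenyl]chroman-3-yl](isopinocampheyl)borane | C[C@H]1[C@H](B[C@H]2Cc3c(OCc4ccccc4)cc(OCc4ccccc4)cc3O[C@@H]2c2cc(OCc3ccccc3)c(OC)c(OCc3ccccc3)c2)C[C@@H]2C[C@H]1C2(C)C | intermediate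
13 | (2R,3S)-5,7-bis(benzyloxy)-2-[3,5-bis(benzyloxy)-4-methoxyphenyl]chroman-3-ol (2,3-trans) | COc1c(OCc2ccccc2)cc([C@H]2Oc3cc(OCc4ccccc4)cc(OCc4ccccc4)c3C[C@@H]2O)cc1OCc1ccccc1 | intermediate
14 | (2R)-5,7-bis(benzyloxy)-2-[3,5-bis(benzyloxy)-4-methoxyphenyl]chroman-3-one | COc1c(OCc2ccccc2)cc([C@H]2Oc3cc(OCc4ccccc4)cc(OCc4ccccc4)c3CC2=O)cc1OCc1ccccc1 | intermediate
15 | (2R,3R)-5,7-bis(benzyloxy)-2-[3,5-bis(benzyloxy)-4-methoxyphenyl]chroman-3-ol (2,3-cis) | COc1c(OCc2ccccc2)cc([C@H]2Oc3cc(OCc4ccccc4)cc(OCc4ccccc4)c3C[C@H]2O)cc1OCc1ccccc1 | intermediate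
16 | 3,4,5-tris(benzyloxy)benzoic acid | OC(=O)c1cc(OCc2ccccc2)c(OCc2ccccc2)c(OCc2ccccc2)c1 | starting material
17 | (2R,3R)-5,7-bis(benzyloxy)-2-[3,5-bis(benzyloxy)-4-methoxyphenyl]chroman-3-yl 3,4,5-tris(benzyloxy)benzoate | COc1c(OCc2ccccc2)cc([C@H]2Oc3cc(OCc4ccccc4)cc(OCc4ccccc4)c3C[C@H]2OC(=O)c2cc(OCc3ccccc3)c(OCc3ccccc3)c(OCc3ccccc3)c2)cc1OCc1ccccc1 | intermediate
18 | 4'-O-methylepigallocatechin-3-O-gallate, (2R,3R) | COc1c(O)cc([C@H]2Oc3cc(O)cc(O)c3C[C@H]2OC(=O)c2cc(O)c(O)c(O)c2)cc1O | target

**Step count.** Total: 11 steps. Longest linear sequence: 9 steps (steps 3, 4, 5, 6, 7, 8, 9, 10, 11, from compound 5 to compound 18). The ring A branch (steps 1, 2, then 5 to 11, from compound 1) is equally long.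

**Steps most likely to fail**

Step 6. The titanium ethylidene may only ethylidenate the ester carbonyl without closing the ring, or may isomerize the allyl group to a propenyl group before cyclization. The fallback sets out from ester 10 and divides the task between two metals. Methylenation of the ester carbonyl with the Petasis reagent Cp2TiMe2 (toluene, 70 °C, dark) should give 2-allyl-3,5-bis(benzyloxy)phenyl 1-[3,5-bis(benzyloxy)-4-methoxyphenyl]vinyl ether F1. Ring-closing olefin metathesis of this diene with (H2IMes)(PCy3)Cl2Ru=CHPh (second-generation Grubbs catalyst, toluene, 70 °C) should then form the C2=C3 bond with loss of ethene. The fallback comes back to the route at flav-2-ene 11.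

Step 7. The facial selectivity of the chiral borane toward this enol ether may be poor, so that alcohol 13 is obtained with insufficient enantiomeric purity. The fallback sets out from 13 of low enantiomeric purity and replaces reagent control by an enzymatic kinetic resolution. With Pseudomonas cepacia lipase and vinyl acetate in tert-butyl methyl ether at 35 °C, the Kazlauskas rule predicts faster acylation of the (3R) carbinol. The minor enantiomer should thus be converted into (2S,3R)-5,7-bis(benzyloxy)-2-[3,5-bis(benzyloxy)-4-methoxyphenyl]chroman-3-yl acetate F2, which is removed by chromatography. The fallback comes back to the route at enantiomerically enriched 13.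

Step 3. Ether cleavage may not stop at the 4-position: the magnesium phenoxide first formed can deliver the Lewis acid to a flanking benzyl ether, so that over-debenzylation or loss of regiocontrol results. The fallback sets out from ester 5 and reverses the order in which the two kinds of ether are installed. Exhaustive hydrogenolysis (H2, Pd/C, EtOAc/MeOH, rt) should give methyl gallate F3. Its 4-OH, para to the ester, is the most acidic of the three, so alkylation with one equivalent of iodomethane under a weak base (KHCO3, DMF, rt) should give methyl 3,5-dihydroxy-4-methoxybenzoate F4. Benzylation of both remaining phenols (BnBr, K2CO3, DMF, 60 °C) then gives the fully protected methyl ester. The fallback comes back to the route at ester 8, which is saponified as in step 4.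

**Further compounds**

F1 | step 6 | 2-allyl-3,5-bis(benzyloxy)phenyl 1-[3,5-bis(benzyloxy)-4-methoxyphenyl]vinyl ether | COc1c(OCc2ccccc2)cc(C(=C)Oc2cc(OCc3ccccc3)cc(OCc3ccccc3)c2CC=C)cc1OCc1ccccc1
F2 | step 7 | (2S,3R)-5,7-bis(benzyloxy)-2-[3,5-bis(benzyloxy)-4-methoxyphenyl]chroman-3-yl acetate | COc1c(OCc2ccccc2)cc([C@@H]2Oc3cc(OCc4ccccc4)cc(OCc4ccccc4)c3C[C@H]2OC(C)=O)cc1OCc1ccccc1
F3 | step 3 | methyl gallate | COC(=O)c1cc(O)c(O)c(O)c1
F4 | step 3 | methyl 3,5-dihydroxy-4-methoxybenzoate | COC(=O)c1cc(O)c(OC)c(O)c1
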